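**Retrosynthetic overview**
- The bromo-enone (C10 bromine, C10=C11) and the three free hydroxyls are unveiled last from a silylated (Z)-alkylidenecyclopentanone.
- C6–C7 is cut by a nickel/chromium coupling of a (Z)-iodomethylidene cyclopentanone with an α-silyloxy aldehyde; this sets C6 and carries the 7Z geometry.
- The only ring is formed once: a bought cyclobutane is enlarged to the cyclopentanone by a 1,2-shift of C12 from C9 to the alkyne carbon C8 in an ethynylcyclobutanol bis-silyl ether.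
- C12–C13 is cut by an enantioselective alkylation of the cyclobutene-1,2-diol enolate with (2Z,5Z)-octadienyl bromide (from 1-bromopent-2-yne and propargyl alcohol).
- The C1–C6 aldehyde comes from cyclohexene oxide by enantioselective rearrangement and unsymmetrical ozonolysis.

Assumptions: prostanoid numbering is used in the discussion (C1 = ester carbon, C12 = ring carbinol carbon); the catalyst antipode in step 4 is chosen so that the S ketone is formed; the catalyst antipode written in step 7 is the one taken to give the stated configuration, and the mirror-image catalyst is used if the sense of induction proves opposite; 6 is the commercial bis-trimethylsilyl ether of cyclobut-1-ene-1,2-diol.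

**Step 1**
Reactants: 1 1-bromopent-2-yne; 2 prop-2-yn-1-ol
Product: 3 octa-2,5-diyn-1-ol
Conditions: CuI (cat.), Cs2CO3, DMF, rt
Reagents that add atoms: none
Why: Copper-mediated sp–sp3 coupling of a terminal alkyne with a propargylic bromide gives the skipped diyne under mild carbonate base without allene formation.

**Step 2**
Reactants: 3 octa-2,5-diyn-1-ol
Product: 4 (2Z,5Z)-octa-2,5-dien-1-ol
Conditions: Ni(OAc)2, NaBH4, H2NCH2CH2NH2, H2 (1 atm), EtOH, rt
Reagents that add atoms: none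
Why: cis-Semihydrogenation on ethylenediamine-poisoned nickel boride delivers H2 syn to both alkynes and sets the 2Z,5Z geometry (C14 and C17 alkenes of the target) without over-reduction.

**Step 3**
Reactants: 4 (2Z,5Z)-octa-2,5-dien-1-ol
Product: 5 (2Z,5Z)-1-bromoocta-2,5-diene
Conditions: CBr4, PPh3, CH2Cl2, 0 °C
Reagents that add atoms: carbon tetrabromide BrC(Br)(Br)Br
Why: Appel bromination proceeds by SN2 at the primary carbon and leaves both Z alkenes untouched.

**Step 4**
Reactants: 6 1,2-bis(trimethylsilyloxy)cyclobut-1-ene; 5 (2Z,5Z)-1-bromoocta-2,5-diene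
Product: 9 (2S)-2-[(2Z,5Z)-octa-2,5-dien-1-yl]-2-(trimethylsilyloxy)cyclobutan-1-one, via lithium enolate 7 (not isolated), via tributyltin enolate 8 (not isolated)
Conditions: MeLi, THF, 0 °C to rt; Bu3SnCl, −78 to 0 °C; then 5 (0.5 equiv), Cr(salen)Cl [10 mol%, antipode giving the 2S ketone; salen = N,N′-bis(3,5-di-tert-butylsalicylidene)-trans-cyclohexane-1,2-diaminate; trivalent chromium], benzene, 4 °C
Reagents that add atoms: none
Why: Proposed new method: chromium salen chloride-catalysed enantioselective alkylation of a tributyltin enolate, whose closest known reaction type is the same catalysis on tetrasubstituted tin enolates of 2-alkylcycloalkanones, is extended here to a four-membered 2-siloxy enolate to create an oxygen-bearing quaternary centre; the chiral trivalent-chromium complex holds the enolate and activates the bromide in its pocket, the large OSiMe3 versus ring CH2 difference distinguishes the enolate faces, C-alkylation by SN2 at the primary allylic carbon keeps both Z alkenes, and the C12 centre is set as S.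

**Step 5**
Reactants: 9 (2S)-2-[(2Z,5Z)-octa-2,5-dien-1-yl]-2-(trimethylsilyloxy)cyclobutan-1-one; 10 ethynylmagnesium bromide
Product: 12 (2S)-1-ethynyl-2-[(2Z,5Z)-octa-2,5-dien-1-yl]-1,2-bis(trimethylsilyloxy)cyclobutane (both C1 epimers), via bromomagnesium alkoxide 11 (not isolated)
Conditions: HC≡CMgBr, THF, −78 to 0 °C; then Me3SiOTf, Et3N, −78 to 0 °C
Reagents that add atoms: trimethylsilyl trifluoromethanesulfonate C[Si](C)(C)OS(=O)(=O)C(F)(F)F
Why: Grignard 1,2-addition to the strained ketone followed by in-flask O-silylation; the new carbinol carbon becomes the C9 carbonyl later so its configuration is irrelevant, and silylating both oxygens makes any silyl shift between them harmless and blocks O-attack on the alkyne.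

**Step 6**
Reactants: 12 (2S)-1-ethynyl-2-[(2Z,5Z)-octa-2,5-dien-1-yl]-1,2-bis(trimethylsilyloxy)cyclobutane
Product: 13 (2Z,3S)-2-(iodomethylidene)-3-[(2Z,5Z)-octa-2,5-dien-1-yl]-3-(trimethylsilyloxy)cyclopentan-1-one
Conditions: NIS (1.1 equiv), Ph3PAuNTf2 (2 mol%, monovalent gold), CH2Cl2, −30 °C, dark
Reagents that add atoms: N-iodosuccinimide O=C1CCC(=O)N1I
Why: Semipinacol-type ring expansion of an alkynylcyclobutanol (gold-activated, iodonium-terminated 1,2-alkyl shift): the more substituted, oxygen-bearing ring carbon migrates anti to the activated alkyne with retention of its configuration, the silyl group leaves to succinimide, and iododeauration with retention places iodine cis to the new C=O, which fixes the Z geometry of the exocyclic alkene.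

**Step 7**
Reactants: 14 cyclohexene oxide
Product: 16 triethyl{[(1R)-cyclohex-2-en-1-yl]oxy}silane, via lithium alkoxide 15 (not isolated)
Conditions: (1S,3R,4R)-3-(pyrrolidin-1-ylmethyl)-2-azabicyclo[2.2.1]heptane (5 mol%), LiN(i-Pr)2, DBU, THF, 0 °C; then Et3SiCl, 0 °C
Reagents that add atoms: chlorotriethylsilane CC[Si](Cl)(CC)CC
Why: Chiral lithium amide-catalysed enantioselective β-elimination (epoxide to allylic alcohol rearrangement) desymmetrises the meso epoxide and sets the R carbinol (C5 of the target), which is trapped as its silyl ether.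

**Step 8**
Reactants: 16 triethyl{[(1R)-cyclohex-2-en-1-yl]oxy}silane
Product: 18 methyl (5R)-6-oxo-5-(triethylsilyloxy)hexanoate, via methoxy hydroperoxide 17 (not isolated)
Conditions: O3, CH2Cl2/MeOH, NaHCO3, −78 °C; then Ac2O, Et3N, 0 °C to rt
Reagents that add atoms: ozone [O-][O+]=O; methanol CO
Why: Ozonolysis with unsymmetrical work-up (Criegee cleavage, methanol trapping, Ac2O/Et3N dehydration): the electron-withdrawing allylic silyloxy group sends the carbonyl oxide to the remote carbon, which becomes the methyl ester, while the proximal carbon becomes the aldehyde and the stereocentre is untouched.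

**Step 9**
Reactants: 13 (2Z,3S)-2-(iodomethylidene)-3-[(2Z,5Z)-octa-2,5-dien-1-yl]-3-(trimethylsilyloxy)cyclopentan-1-one; 18 methyl (5R)-6-oxo-5-(triethylsilyloxy)hexanoate
Product: 19 methyl (5R,6S,7Z)-7-{(2S)-2-[(2Z,5Z)-octa-2,5-dien-1-yl]-5-oxo-2-(trimethylsilyloxy)cyclopentylidene}-5-(triethylsilyloxy)-6-(trimethylsilyloxy)heptanoate
Conditions: CrCl2 (15 mol%, divalent chromium), NiCl2 (3 mol%), Mn powder, Me3SiCl, DMF/DME, rt
Reagents that add atoms: chlorotrimethylsilane C[Si](C)(C)Cl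
Why: Nozaki–Hiyama–Kishi coupling run catalytic in chromium with Mn/Me3SiCl turnover: the alkenylchromium keeps the Z geometry and adds to the α-silyloxy aldehyde in the Felkin–Anh sense to give the 5,6-anti (6S) carbinol (minor 6-epimer removed by chromatography), which is silylated in the flask so the Z γ-hydroxy enone never closes to a hemiketal or furan.

**Step 10**
Reactants: 19 methyl (5R,6S,7Z)-7-{(2S)-2-[(2Z,5Z)-octa-2,5-dien-1-yl]-5-oxo-2-(trimethylsilyloxy)cyclopentylidene}-5-(triethylsilyloxy)-6-(trimethylsilyloxy)heptanoate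
Product: 21 methyl (5R,6S,7Z)-7-{(2R)-4-bromo-2-[(2Z,5Z)-octa-2,5-dien-1-yl]-5-oxo-2-(trimethylsilyloxy)cyclopentylidene}-5-(triethylsilyloxy)-6-(trimethylsilyloxy)heptanoate (both C4 epimers), via silyl dienol ether 20 (not isolated)
Conditions: LiN(SiMe3)2, Me3SiCl, THF, −78 °C; then NBS, THF, −78 °C
Reagents that add atoms: N-bromosuccinimide O=C1CCC(=O)N1Br
Why: Kinetic α′-enolisation of the enone with in situ silylation, then electrophilic bromination of the silyl dienol ether, puts bromine on C10 only; NBS does not touch the isolated Z alkenes at −78 °C (the ring descriptor changes from S to R only through CIP priorities).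

**Step 11**
Reactants: 21 methyl (5R,6S,7Z)-7-{(2R)-4-bromo-2-[(2Z,5Z)-octa-2,5-dien-1-yl]-5-oxo-2-(trimethylsilyloxy)cyclopentylidene}-5-(triethylsilyloxy)-6-(trimethylsilyloxy)heptanoate
Product: 25 methyl (5R,6S,7Z)-7-{(2R)-4-bromo-2-[(2Z,5Z)-octa-2,5-dien-1-yl]-5-oxo-2-(trimethylsilyloxy)cyclopent-3-en-1-ylidene}-5-(triethylsilyloxy)-6-(trimethylsilyloxy)heptanoate, via lithium bromoenolate 22 (not isolated), via bromo selenide 23 (not isolated), via selenoxide 24 (not isolated)
Conditions: LiN(SiMe3)2, THF, −78 °C; PhSeBr, −78 °C; then H2O2 (30%), pyridine, CH2Cl2, 0 °C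
Reagents that add atoms: none
Why: Selenenylation of the bromo-enolate followed by selenoxide syn-elimination toward the only β-hydrogens (C11) gives the 2-bromo enone without an electrophilic bromine source that would attack the skipped diene.

**Step 12**
Reactants: 25 methyl (5R,6S,7Z)-7-{(2R)-4-bromo-2-[(2Z,5Z)-octa-2,5-dien-1-yl]-5-oxo-2-(trimethylsilyloxy)cyclopent-3-en-1-ylidene}-5-(triethylsilyloxy)-6-(trimethylsilyloxy)heptanoate
Product: 26 methyl (5R,6S,7Z)-7-{(2R)-4-bromo-2-hydroxy-2-[(2Z,5Z)-octa-2,5-dien-1-yl]-5-oxocyclopent-3-en-1-ylidene}-5,6-dihydroxyheptanoate (CNP0241880.1)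
Conditions: HF·pyridine, pyridine, THF, 0 °C to rt
Reagents that add atoms: none
Why: Buffered fluoride desilylation frees the three hydroxyls without base (no ester exchange, lactonisation or enone isomerisation) and touches no stereocentre or alkene geometry.

**Compound list**
1 | 1-bromopent-2-yne | CCC#CCBr | starting material
2 | prop-2-yn-1-ol | C#CCO | starting material
3 | octa-2,5-diyn-1-ol | CCC#CCC#CCO | intermediate
4 | (2Z,5Z)-octa-2,5-dien-1-ol | CC/C=C\C/C=C\CO | intermediate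
5 | (2Z,5Z)-1-bromoocta-2,5-diene | CC/C=C\C/C=C\CBr | intermediate
6 | 1,2-bis(trimethylsilyloxy)cyclobut-1-ene | C[Si](C)(C)OC1=C(O[Si](C)(C)C)CC1 | starting material
7 | lithium 2-(trimethylsilyloxy)cyclobut-1-en-1-olate | [Li+].[O-]C1=C(O[Si](C)(C)C)CC1 | intermediate
8 | tributyl{[2-(trimethylsilyloxy)cyclobut-1-en-1-yl]oxy}stannane (O-bound form of the tin enolate) | CCCC[Sn](CCCC)(CCCC)OC1=C(O[Si](C)(C)C)CC1 | intermediate
9 | (2S)-2-[(2Z,5Z)-octa-2,5-dien-1-yl]-2-(trimethylsilyloxy)cyclobutan-1-one | CC/C=C\C/C=C\C[C@]1(O[Si](C)(C)C)C(=O)CC1 | intermediate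
10 | ethynylmagnesium bromide | C#C[Mg]Br | starting material
11 | bromomagnesium (2S)-1-ethynyl-2-[(2Z,5Z)-octa-2,5-dien-1-yl]-2-(trimethylsilyloxy)cyclobutan-1-olate (C1 epimers) | CC/C=C\C/C=C\C[C@]1(O[Si](C)(C)C)C(C#C)(O[Mg]Br)CC1 | intermediate
12 | (2S)-1-ethynyl-2-[(2Z,5Z)-octa-2,5-dien-1-yl]-1,2-bis(trimethylsilyloxy)cyclobutane (C1 epimers) | CC/C=C\C/C=C\C[C@]1(O[Si](C)(C)C)C(C#C)(O[Si](C)(C)C)CC1 | intermediate
13 | (2Z,3S)-2-(iodomethylidene)-3-[(2Z,5Z)-octa-2,5-dien-1-yl]-3-(trimethylsilyloxy)cyclopentan-1-one | CC/C=C\C/C=C\C[C@@]1(O[Si](C)(C)C)CCC(=O)/C1=C\I | intermediate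
14 | cyclohexene oxide (7-oxabicyclo[4.1.0]heptane) | C1CCC2OC2C1 | starting material
15 | lithium (1R)-cyclohex-2-en-1-olate | [Li+].[O-][C@H]1C=CCCC1 | intermediate
16 | triethyl{[(1R)-cyclohex-2-en-1-yl]oxy}silane | CC[Si](CC)(CC)O[C@H]1C=CCCC1 | intermediate
17 | (2R)-6-hydroperoxy-6-methoxy-2-(triethylsilyloxy)hexanal (C6 epimers) | O=C[C@H](O[Si](CC)(CC)CC)CCCC(OC)OO | intermediate
18 | methyl (5R)-6-oxo-5-(triethylsilyloxy)hexanoate | O=C[C@H](O[Si](CC)(CC)CC)CCCC(=O)OC | intermediate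
19 | methyl (5R,6S,7Z)-7-{(2S)-2-[(2Z,5Z)-octa-2,5-dien-1-yl]-5-oxo-2-(trimethylsilyloxy)cyclopentylidene}-5-(triethylsilyloxy)-6-(trimethylsilyloxy)heptanoate | CC/C=C\C/C=C\C[C@@]1(O[Si](C)(C)C)CCC(=O)/C1=C\[C@H](O[Si](C)(C)C)[C@H](O[Si](CC)(CC)CC)CCCC(=O)OC | intermediate
20 | methyl (5R,6S,7Z)-7-{(2R)-2-[(2Z,5Z)-octa-2,5-dien-1-yl]-2,5-bis(trimethylsilyloxy)cyclopent-4-en-1-ylidene}-5-(triethylsilyloxy)-6-(trimethylsilyloxy)heptanoate | CC/C=C\C/C=C\C[C@@]1(O[Si](C)(C)C)CC=C(O[Si](C)(C)C)/C1=C\[C@H](O[Si](C)(C)C)[C@H](O[Si](CC)(CC)CC)CCCC(=O)OC | intermediate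
21 | methyl (5R,6S,7Z)-7-{(2R)-4-bromo-2-[(2Z,5Z)-octa-2,5-dien-1-yl]-5-oxo-2-(trimethylsilyloxy)cyclopentylidene}-5-(triethylsilyloxy)-6-(trimethylsilyloxy)heptanoate (C4 epimers) | CC/C=C\C/C=C\C[C@@]1(O[Si](C)(C)C)CC(Br)C(=O)/C1=C\[C@H](O[Si](C)(C)C)[C@H](O[Si](CC)(CC)CC)CCCC(=O)OC | intermediate
22 | lithium enolate of 21 (4-bromo-cyclopent-4-en-5-olate) | [Li+].CC/C=C\C/C=C\C[C@@]1(O[Si](C)(C)C)CC(Br)=C([O-])/C1=C\[C@H](O[Si](C)(C)C)[C@H](O[Si](CC)(CC)CC)CCCC(=O)OC | intermediate
23 | 4-bromo-4-(phenylselanyl) derivative of 21 | CC/C=C\C/C=C\C[C@@]1(O[Si](C)(C)C)CC(Br)([Se]c2ccccc2)C(=O)/C1=C\[C@H](O[Si](C)(C)C)[C@H](O[Si](CC)(CC)CC)CCCC(=O)OC | intermediate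
24 | selenoxide of 23 | CC/C=C\C/C=C\C[C@@]1(O[Si](C)(C)C)CC(Br)([Se](=O)c2ccccc2)C(=O)/C1=C\[C@H](O[Si](C)(C)C)[C@H](O[Si](CC)(CC)CC)CCCC(=O)OC | intermediate
25 | methyl (5R,6S,7Z)-7-{(2R)-4-bromo-2-[(2Z,5Z)-octa-2,5-dien-1-yl]-5-oxo-2-(trimethylsilyloxy)cyclopent-3-en-1-ylidene}-5-(triethylsilyloxy)-6-(trimethylsilyloxy)heptanoate | CC/C=C\C/C=C\C[C@@]1(O[Si](C)(C)C)C=C(Br)C(=O)/C1=C\[C@H](O[Si](C)(C)C)[C@H](O[Si](CC)(CC)CC)CCCC(=O)OC | intermediate
26 | methyl (5R,6S,7Z)-7-{(2R)-4-bromo-2-hydroxy-2-[(2Z,5Z)-octa-2,5-dien-1-yl]-5-oxocyclopent-3-en-1-ylidene}-5,6-dihydroxyheptanoate | CC/C=C\C/C=C\C[C@@]1(O)C=C(Br)C(=O)/C1=C\[C@H](O)[C@H](O)CCCC(=O)OC | target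

**Step count**
Total: 12 steps. Longest linear sequence: 10 steps (1, 2, 3, 4, 5, 6, 9, 10, 11, 12); steps 7 and 8 form the side branch.

**Three steps most likely to fail**

Step 4 (proposed new step; risk: low ee or slow alkylation of the siloxy tin enolate). The fallback uses known chemistry and sets out from 6 and 5. Cleave 6 with MeLi to the lithium enolate 7 and alkylate it directly with 5 in THF/DMPU, the classical alkylation of a lithium enolate freed from a silyl enol ether. This gives racemic 2-[(2Z,5Z)-octa-2,5-dien-1-yl]-2-(trimethylsilyloxy)cyclobutan-1-one F1. F1 is resolved by preparative chromatography on a chiral stationary phase (supercritical CO2), which comes back to the route at 9.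

Step 6 (risk: the iodonium source attacks the homoallylic Z alkene next to the C12 silyl ether, the terminal C–H is iodinated, or the ring CH2 migrates instead of C12). The fallback carries the side chain as a skipped diyne through the electrophilic step and sets out from 3.
- Appel bromination of 3 gives 1-bromoocta-2,5-diyne F2.
- The step 4 alkylation of tin enolate 8 with F2 gives (2S)-2-(octa-2,5-diyn-1-yl)-2-(trimethylsilyloxy)cyclobutan-1-one F3.
- HC≡CMgBr then Me3SiOTf gives, through bromomagnesium (2S)-1-ethynyl-2-(octa-2,5-diyn-1-yl)-2-(trimethylsilyloxy)cyclobutan-1-olate F4, the ether (2S)-1-ethynyl-2-(octa-2,5-diyn-1-yl)-1,2-bis(trimethylsilyloxy)cyclobutane F5.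
- Metal-free NIS in MeCN at 0 °C (iodonium-induced alkynol ring expansion) gives (2Z,3S)-2-(iodomethylidene)-3-(octa-2,5-diyn-1-yl)-3-(trimethylsilyloxy)cyclopentan-1-one F6.
- Nickel/chromium coupling with 18 as in step 9 gives methyl (5R,6S,7Z)-7-[(2S)-2-(octa-2,5-diyn-1-yl)-5-oxo-2-(trimethylsilyloxy)cyclopentylidene]-5-(triethylsilyloxy)-6-(trimethylsilyloxy)heptanoate F7.
- cis-Semihydrogenation of the two internal alkynes of F7 (Ni(OAc)2, NaBH4, ethylenediamine, H2) comes back to the route at 19.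

Step 11 (risk: the bromo-enolate decomposes or the selenenylation at the brominated carbon stalls). The fallback avoids strong base and selenium and sets out from 21. Soft enolisation (Me3SiOTf, Et3N, CH2Cl2, 0 °C) gives methyl (5R,6S,7Z)-7-{(2R)-4-bromo-2-[(2Z,5Z)-octa-2,5-dien-1-yl]-2,5-bis(trimethylsilyloxy)cyclopent-4-en-1-ylidene}-5-(triethylsilyloxy)-6-(trimethylsilyloxy)heptanoate F8. Dehydrogenation of F8 with the IBX·4-methoxypyridine N-oxide complex in DMSO at rt (hypervalent-iodine oxidation of a silyl enol ether to the enone) comes back to the route at 25.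

**Further compounds**
F1 | step 4 | racemic 2-[(2Z,5Z)-octa-2,5-dien-1-yl]-2-(trimethylsilyloxy)cyclobutan-1-one | CC/C=C\C/C=C\CC1(O[Si](C)(C)C)C(=O)CC1
F2 | step 6 | 1-bromoocta-2,5-diyne | CCC#CCC#CCBr
F3 | step 6 | (2S)-2-(octa-2,5-diyn-1-yl)-2-(trimethylsilyloxy)cyclobutan-1-one | CCC#CCC#CC[C@]1(O[Si](C)(C)C)C(=O)CC1
F4 | step 6 | bromomagnesium (2S)-1-ethynyl-2-(octa-2,5-diyn-1-yl)-2-(trimethylsilyloxy)cyclobutan-1-olate | CCC#CCC#CC[C@]1(O[Si](C)(C)C)C(C#C)(O[Mg]Br)CC1
F5 | step 6 | (2S)-1-ethynyl-2-(octa-2,5-diyn-1-yl)-1,2-bis(trimethylsilyloxy)cyclobutane | CCC#CCC#CC[C@]1(O[Si](C)(C)C)C(C#C)(O[Si](C)(C)C)CC1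
F6 | step 6 | (2Z,3S)-2-(iodomethylidene)-3-(octa-2,5-diyn-1-yl)-3-(trimethylsilyloxy)cyclopentan-1-one | CCC#CCC#CC[C@@]1(O[Si](C)(C)C)CCC(=O)/C1=C\I
F7 | step 6 | methyl (5R,6S,7Z)-7-[(2S)-2-(octa-2,5-diyn-1-yl)-5-oxo-2-(trimethylsilyloxy)cyclopentylidene]-5-(triethylsilyloxy)-6-(trimethylsilyloxy)heptanoate | CCC#CCC#CC[C@@]1(O[Si](C)(C)C)CCC(=O)/C1=C\[C@H](O[Si](C)(C)C)[C@H](O[Si](CC)(CC)CC)CCCC(=O)OC
F8 | step 11 | methyl (5R,6S,7Z)-7-{(2R)-4-bromo-2-[(2Z,5Z)-octa-2,5-dien-1-yl]-2,5-bis(trimethylsilyloxy)cyclopent-4-en-1-ylidene}-5-(triethylsilyloxy)-6-(trimethylsilyloxy)heptanoate | CC/C=C\C/C=C\C[C@@]1(O[Si](C)(C)C)CC(Br)=C(O[Si](C)(C)C)/C1=C\[C@H](O[Si](C)(C)C)[C@H](O[Si](CC)(CC)CC)CCCC(=O)OC
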